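## The problem

Indane numbering is used throughout: C1 carries the aroyl group (ketone carbon C8), C2 the 3,5-dihydroxyphenyl group, C3 the 4-hydroxyphenyl group; ring A is the benzo ring (hydroxyls at C4 and C6, C4 next to C3a) and ring B the five-membered ring. As drawn, the target 25 is the all-cis (1R,2R,3R) isomer, so three bulky groups sit on one face of ring B. This arrangement is the less stable one. C1 is benzylic and alpha to the C8 ketone, so base or acid can epimerise it, and the cis C1 aroyl and C2 resorcinol groups are placed for Friedel–Crafts cyclodehydration under strong Lewis acids. C1 therefore has to be locked until late and the last steps have to be close to neutral. C2 is the only centre that cannot enolise or ionise; once set it can direct C3, because a hydride added to a C3 benzylic cation enters anti to the C2 aryl group. There is no chiral-pool handle, so the absolute configuration must come from a catalyst. The six phenols need protection that survives fluoride, organolithiums, hydride and acid and comes off without acid or base. The enabling feature is that C8 on C1 and the C3 carbon are 1,3-cis across ring B, so C8 and an oxygen on C3 can be tied as a lactone bridging over C2. The chain C8–C1–C2 is then an enal whose beta-carbon C2 must attack a ketone carbon C3 held ortho on ring A, which is a homoenolate pattern.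

## Retrosynthesis

**25 from 24.** The six O–benzyl bonds are cut last. Benzyl ethers are preferred to methyl ethers because hydrogenolysis is neutral, whereas boron tribromide would expose the labile C1 centre and the cis aroyl/aryl pair to a strong Lewis acid. The forward step must cleave six benzyl ethers and spare the aryl ketone.

**24 from 23.** The C3–H bond is cut back to a C3 tertiary alcohol. C3 is doubly benzylic and flanked by an ortho,para-dialkoxy ring, so its cation forms at low temperature. Hydride then enters anti to the C2 aryl and C1 aroyl groups, which gives the cis C3 aryl group that equilibration would never give. The configuration of the C3 alcohol in 23 is irrelevant. The forward step must ionise C3–OH without reducing the C8 ketone.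

**23 from 19 and 20.** The C8–aryl bond is cut, with lactone 19 as the acyl donor and aryllithium 21 (from bromide 20) as the nucleophile. The lactone is preferred to an open ester or amide for three reasons: C1 is a bridgehead of the 2-oxabicyclo[2.2.1]heptan-3-one and cannot enolise, the bridged lithium lactolate 22 resists a second addition, and the C3 oxygen needed for the next step is released in the same event.

**19 from 18 (key disconnection).** The C2–C3 bond and the O–C8 bond are cut together. This removes ring B, the lactone ring and all three stereocentres and leaves the achiral keto enal 18. Cutting C1–C2 (Michael-type closure) or C3–C3a (Friedel–Crafts closure) instead would deliver the stable 2,3-trans series and leave C1 unprotected. The forward reaction asks a chiral carbene to make C2 nucleophilic, to choose its face, and to deliver C8 as an acylating agent to the new alkoxide.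

**18 from 17 from 16.** These are oxidation-level changes only. The C1=C2 alkene is most reliably made at the ester level (16). A conjugated ester cannot be reduced selectively beside a diaryl ketone, so both are reduced to diol 17 and both are re-oxidised.

**16 from 11 and 12.** The C1=C2 bond is cut as an aldol condensation between the arylacetate 11 and the commercially available aldehyde 12. This brings in the C2 carbon with its resorcinol ring. The ketone of 11 has no alpha-hydrogen and cannot interfere as a nucleophile.

**11 from 8 and 9.** The C1–C7a and C3–C3a bonds to ring A are cut at once, as an aryne insertion into the alpha C–C(=O) bond of the commercially available beta-keto ester 9. The alkoxy group of aryne 10 puts the aroyl group next to oxygen (future C4) and the acetate arm on the unflanked carbon, which is the pattern 25 requires. Friedel–Crafts acylation of a 3,5-dialkoxyphenylacetate would need Lewis acids that threaten benzyl ethers and could give positional isomers.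

**8 from 1.** The silyl aryl triflate 8 comes from the commercially available phenol 1 in three steps: carbamate 2, carbamate-directed ortho-silylation to 6, then carbamate cleavage and triflation. The directing group fixes the silicon between two oxygens, which bromination of 1 would not guarantee.

## Roads not taken

**Alternative 1:** Here ring A is joined to C1 and C3 by inserting 3,5-dimethoxybenzyne into a symmetric 1,3-diaryl-1,3-diketone. The diketone carbon adds to the aryne and one aroyl group migrates to the neighbouring ring carbon. This gives 2-{2-[4-(benzyloxy)benzoyl]-3,5-dimethoxyphenyl}-1-[4-(benzyloxy)phenyl]ethanone A1.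
- Merits: both aryl ketones, C8 included, arrive in one step of a well-established reaction class from a cheap symmetric partner, and no organolithium is needed later. In security of the key step this road is better than the chosen one; it is the same reaction class as step 4 here.
- Weak points: A1 is achiral and has no ring B. C2 and its aryl group still have to be inserted between C1 and C3, and closing C2–C3 then needs the same polarity reversal at C2 as the chosen plan, so the hard bond is only postponed. C1 is alpha to a ketone from the start and cannot be held. All three stereocentres and the absolute configuration remain open, and two kinds of protecting group must be removed.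
- Comparison: the chosen plan carries more risk in one step, but if that step works it delivers both rings, the C2–C3 bond, the absolute configuration and a locked C1 in a single catalytic operation.

**Alternative 2:** Here C7a–C1 and C2–C3 are made by a rhodium-catalysed annulation of an ortho-aroylarylboronic acid with an internal alkyne under a chiral-diene complex derived from [Rh(OH)(cod)]2. The aryl group adds to the alkyne and the alkenylrhodium adds to the ketone, giving indenol A2 with the C3 carbinol set and a silyl ether at C8.
- Merits: the annulation has close precedent with good enantiocontrol, and it is convergent. In these respects it is stronger than the carbene step.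
- Weak points: the remaining two centres need syn-hydrogenation of a tetrasubstituted, fully aryl-substituted C1=C2 alkene. The C3 hydroxyl must then be replaced by hydride in acid while a 4-methoxybenzylic silyl ether sits at C8, and that ether would ionise as well. C8 is carried at the wrong oxidation level as a stereorandom centre and must be deprotected and oxidised next to the labile C1. The doubly ortho-substituted boronic acid is prone to protodeboronation.
- Comparison: the chosen plan has the less certain ring-forming step. Against that it has no alkene hydrogenation, no redox work at C8 after C1 is set, and a C1 centre that cannot epimerise until the ketone is unveiled.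

**Alternative 3:** Here C1–C7a is made by photochemical ring contraction of a cis-3,4-diaryl-2-diazo-1-tetralone. Loss of N2, migration of the ring A carbon and capture of the ketene by N,O-dimethylhydroxylamine give the all-cis amide A3.
- Merits: every reaction is of a known type, the amide is at the right level for aryl ketone formation, and protonation of the ketene adduct anti to the C2 aryl group should give cis C1. On precedent this is the safest of the four roads.
- Weak points: the stereochemical problem is moved into the tetralone, whose cis-3,4-diaryl pair is itself the less stable arrangement and must be made as one enantiomer first. Diazo transfer next to a C3 aryl group needs an activating acyl group. The route is linear and long. The aryl ketone must still be made from an epimerisable all-cis amide with a basic organometallic.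
- Comparison: the chosen plan is shorter and sets the absolute configuration catalytically on an achiral precursor. It accepts a key step without direct precedent, and a fallback is given for it.

Key step: step 8

Assumption: a single antipode of the aminoindanol-derived triazolium salt is used in step 8; which antipode gives the (1R,2R,3R) series must be found by experiment (both are commercially available), and catalyst-bound species of the carbene cycle are described in words without compound numbers.

**Step 1**
Reactants: 1 3,5-bis(benzyloxy)phenol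
Product: 2 3,5-bis(benzyloxy)phenyl N-(propan-2-yl)carbamate
Conditions: i-PrNCO, Et3N (cat.), CH2Cl2, 23 °C
Reagents that add atoms: isopropyl isocyanate, CC(C)N=C=O
Why: Base-catalysed addition of the phenol to the isocyanate (carbamoylation); the N-monoalkyl carbamate directs the ortho-metalation of step 2 and can be removed in step 3 without acid.

**Step 2**
Reactants: 2 3,5-bis(benzyloxy)phenyl N-(propan-2-yl)carbamate
Product: 6 3,5-bis(benzyloxy)-2-(trimethylsilyl)phenyl N-(propan-2-yl)carbamate, via N-silyl carbamate 3 (not isolated), via aryllithium 4 (not isolated), via bis-silylated carbamate 5 (not isolated)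
Conditions: t-BuMe2SiOTf, TMEDA, Et2O, 0 to 23 °C; n-BuLi, TMEDA, −78 °C; Me3SiCl, −78 to 23 °C; aq. NaHSO4
Reagents that add atoms: chlorotrimethylsilane, C[Si](C)(C)Cl
Why: Directed ortho-metalation: N-silylation masks the N–H, n-BuLi/TMEDA removes the proton between the carbamate and a benzyloxy group (C2 and C6 are equivalent), Me3SiCl traps the aryllithium and the N–Si bond is lost in the acidic work-up. At −78 °C lithiation at this doubly activated ring position should outrun deprotonation of the benzylic CH2 groups.

**Step 3**
Reactants: 6 3,5-bis(benzyloxy)-2-(trimethylsilyl)phenyl N-(propan-2-yl)carbamate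
Product: 8 3,5-bis(benzyloxy)-2-(trimethylsilyl)phenyl trifluoromethanesulfonate, via silylphenol 7 (not isolated)
Conditions: DBU, Et2NH, MeCN, 40 °C; then PhNTf2, 23 °C
Reagents that add atoms: N-phenylbis(trifluoromethanesulfonimide), O=S(=O)(N(c1ccccc1)S(=O)(=O)C(F)(F)F)C(F)(F)F
Why: Base-induced E1cB cleavage of the N–H carbamate (the isocyanate is taken up by Et2NH) frees the phenoxide, which is triflated in the same flask to give the fluoride-triggered aryne precursor.

**Step 4**
Reactants: 8 3,5-bis(benzyloxy)-2-(trimethylsilyl)phenyl trifluoromethanesulfonate; 9 ethyl 3-[4-(benzyloxy)phenyl]-3-oxopropanoate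
Product: 11 ethyl 2-{3,5-bis(benzyloxy)-2-[4-(benzyloxy)benzoyl]phenyl}acetate, via aryne 10 (not isolated)
Conditions: CsF, MeCN, 80 °C
Reagents that add atoms: none
Why: Aryne acyl-alkylation (formal insertion of an aryne into the alpha C–C(=O) bond of a beta-keto ester): the keto ester carbon adds to the aryne carbon remote from the benzyloxy group, the aryl anion next to oxygen adds to the ketone, and ring opening of the four-membered alkoxide moves the aroyl group onto the ring. This puts the aroyl carbon (future C3) beside the benzyloxy group (future C4) and the acetate carbon (future C1) on the unflanked position.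

**Step 5**
Reactants: 11 ethyl 2-{3,5-bis(benzyloxy)-2-[4-(benzyloxy)benzoyl]phenyl}acetate; 12 3,5-bis(benzyloxy)benzaldehyde
Product: 16 ethyl (2E)-2-{3,5-bis(benzyloxy)-2-[4-(benzyloxy)benzoyl]phenyl}-3-[3,5-bis(benzyloxy)phenyl]prop-2-enoate, via lithium enolate 13 (not isolated), via lithium aldolate 14 (not isolated), via acetoxy ester 15 (not isolated)
Conditions: LiN(SiMe3)2, THF, −78 °C; 12; Ac2O, −78 to 0 °C; DBU, 23 °C
Reagents that add atoms: none
Why: Aldol condensation in one flask: enolate addition to the aldehyde, acetylation of the aldolate and E1cB elimination. The ketone has no alpha-hydrogen and the enolate carbon cannot reach it; the conjugated E ester, with the ester group trans to the new aryl group, is the expected isomer.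

**Step 6**
Reactants: 16 ethyl (2E)-2-{3,5-bis(benzyloxy)-2-[4-(benzyloxy)benzoyl]phenyl}-3-[3,5-bis(benzyloxy)phenyl]prop-2-enoate
Product: 17 (2E)-2-{3,5-bis(benzyloxy)-2-[[4-(benzyloxy)phenyl](hydroxy)methyl]phenyl}-3-[3,5-bis(benzyloxy)phenyl]prop-2-en-1-ol
Conditions: i-Bu2AlH (excess), CH2Cl2, −78 to 0 °C; aq. KNaC4H4O6
Reagents that add atoms: none
Why: Hydride reduction: excess i-Bu2AlH takes the conjugated ester to the allylic alcohol by 1,2-reduction and the diaryl ketone to the carbinol. The new carbinol centre is unimportant because step 7 removes it.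

**Step 7**
Reactants: 17 (2E)-2-{3,5-bis(benzyloxy)-2-[[4-(benzyloxy)phenyl](hydroxy)methyl]phenyl}-3-[3,5-bis(benzyloxy)phenyl]prop-2-en-1-ol
Product: 18 (2E)-2-{3,5-bis(benzyloxy)-2-[4-(benzyloxy)benzoyl]phenyl}-3-[3,5-bis(benzyloxy)phenyl]prop-2-enal
Conditions: Dess–Martin periodinane, NaHCO3, CH2Cl2, 0 to 23 °C
Reagents that add atoms: none
Why: Dess–Martin oxidation returns both the allylic and the diarylmethyl alcohol to the carbonyl level. The buffer keeps the electron-rich carbinol from ionising and the alkene geometry is kept.

**Step 8**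
Reactants: 18 (2E)-2-{3,5-bis(benzyloxy)-2-[4-(benzyloxy)benzoyl]phenyl}-3-[3,5-bis(benzyloxy)phenyl]prop-2-enal
Product: 19 (1R,2R,3R)-4,6-bis(benzyloxy)-3-[4-(benzyloxy)phenyl]-2-[3,5-bis(benzyloxy)phenyl]-3-hydroxy-2,3-dihydro-1H-indene-1-carboxylic acid 1,3-lactone (benzo-fused 2-oxabicyclo[2.2.1]heptan-3-one; C8, the C3 oxygen and the C2 aryl group on one face)
Conditions: cis-2-(2,4,6-trimethylphenyl)-5a,10b-dihydro-4H,6H-indeno[2,1-b][1,2,4]triazolo[4,3-d][1,4]oxazin-2-ium chloride (15 mol %, its enantiomer chosen for the (1R,2R,3R) lactone), DBU (15 mol %), LiCl (1 equiv), 4 Å molecular sieves, THF, 40 °C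
Reagents that add atoms: none
Why: Proposed new method: the carbene adds to the aldehyde of 18 and proton transfer gives the hydroxy-enamine (Breslow intermediate), whose vinylogous carbon C2 reacts as a homoenolate and adds to the ketone carbon C3 on the neighbouring ring position; tautomerisation gives the C8 acyl azolium, which the new tertiary alkoxide acylates to close the lactone and release the carbene. The closest known reaction type is the carbene-catalysed homoenolate annulation of enals with aldehydes or activated ketones to gamma-butyrolactones, which has not been shown for an intramolecular, electron-rich diaryl ketone or for a bridged product. Ring B closes 5-exo-trig at the C=O group with the tether on the central carbon of the oxyallyl nucleophile, the topology of intramolecular allylmetal additions that give 3-methylenecyclopentanols; the lactone closes 5-exo-trig at the acyl azolium carbon. C2 is set by the chiral triazolium, which shields one face of the homoenolate carbon; C3 follows from C2 because the two aryl groups avoid each other across the forming bond, which puts the alkoxide on the face of the C2 aryl group; C1 is fixed by the bridge, since only the epimer with C8 cis to the C3 oxygen can lactonise and the acyl azolium alpha-centre can equilibrate before it does. The step needs homoenolate reactivity over acyl-anion addition and over beta-protonation: the N-mesityl triazolium and the alpha-aryl group disfavour bond formation at C8, a crossed-benzoin adduct would revert whereas lactonisation does not, and sieves keep proton sources out. LiCl is added to activate the deactivated ketone.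

**Step 9**
Reactants: 19 the lactone of step 8; 20 1-(benzyloxy)-4-bromobenzene
Product: 23 [(1R,2R,3R)-4,6-bis(benzyloxy)-3-[4-(benzyloxy)phenyl]-2-[3,5-bis(benzyloxy)phenyl]-3-hydroxy-2,3-dihydro-1H-inden-1-yl][4-(benzyloxy)phenyl]methanone, via aryllithium 21 (not isolated), via lithium lactolate 22 (not isolated)
Conditions: 20, n-BuLi, THF, −78 °C; then 19, THF, −78 °C; AcOH, −78 °C
Reagents that add atoms: none
Why: Bromine–lithium exchange, then 1,2-addition of the aryllithium to the lactone carbonyl; the bridged lithium lactolate should persist at −78 °C and open to the ketone only on protonation, so one aryl group adds. C1 is a bridgehead of the lactone and cannot be enolised (Bredt's rule), so it stays cis; the cold acetic acid quench keeps base away from the freed ketone.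

**Step 10**
Reactants: 23 the hydroxy ketone of step 9
Product: 24 [(1R,2R,3R)-4,6-bis(benzyloxy)-3-[4-(benzyloxy)phenyl]-2-[3,5-bis(benzyloxy)phenyl]-2,3-dihydro-1H-inden-1-yl][4-(benzyloxy)phenyl]methanone (all-cis)
Conditions: Et3SiH, CF3CO2H, CH2Cl2, −78 to −20 °C
Reagents that add atoms: none
Why: Ionic hydrogenation: acid ionises the tertiary, doubly benzylic C3–OH (cation stabilised by the 2,4-dialkoxyaryl and 4-alkoxyphenyl groups) well below the temperature at which an aryl ketone is reduced. Et3SiH delivers hydride to the face opposite the C2 aryl and C1 aroyl groups, so the C3 aryl group ends cis to both.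

**Step 11**
Reactants: 24 the hexabenzyl ether of step 10
Product: 25 [(1R,2R,3R)-2-(3,5-dihydroxyphenyl)-4,6-dihydroxy-3-(4-hydroxyphenyl)-2,3-dihydro-1H-inden-1-yl](4-hydroxyphenyl)methanone
Conditions: H2 (1 atm), Pd/C (10% Pd), EtOAc–MeOH, 23 °C
Reagents that add atoms: none
Why: Catalytic hydrogenolysis of the six aryl benzyl ethers under neutral conditions. No acid or base reaches the epimerisable C1 or the cis aroyl/aryl pair, and aryl benzyl ethers cleave faster than an aryl ketone is reduced, so the reaction is stopped after uptake of six equivalents of H2.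

## Compound list

1 | 3,5-bis(benzyloxy)phenol | Oc1cc(OCc2ccccc2)cc(OCc2ccccc2)c1 | starting material
2 | 3,5-bis(benzyloxy)phenyl N-(propan-2-yl)carbamate | CC(C)NC(=O)Oc1cc(OCc2ccccc2)cc(OCc2ccccc2)c1 | intermediate
3 | 3,5-bis(benzyloxy)phenyl N-[tert-butyl(dimethyl)silyl]-N-(propan-2-yl)carbamate (not isolated) | CC(C)N([Si](C)(C)C(C)(C)C)C(=O)Oc1cc(OCc2ccccc2)cc(OCc2ccccc2)c1 | intermediate
4 | 2-lithio derivative of 3 (not isolated) | CC(C)N([Si](C)(C)C(C)(C)C)C(=O)Oc1c([Li])c(OCc2ccccc2)cc(OCc2ccccc2)c1 | intermediate
5 | 3,5-bis(benzyloxy)-2-(trimethylsilyl)phenyl N-[tert-butyl(dimethyl)silyl]-N-(propan-2-yl)carbamate (not isolated) | CC(C)N([Si](C)(C)C(C)(C)C)C(=O)Oc1c([Si](C)(C)C)c(OCc2ccccc2)cc(OCc2ccccc2)c1 | intermediate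
6 | 3,5-bis(benzyloxy)-2-(trimethylsilyl)phenyl N-(propan-2-yl)carbamate | CC(C)NC(=O)Oc1c([Si](C)(C)C)c(OCc2ccccc2)cc(OCc2ccccc2)c1 | intermediate
7 | 3,5-bis(benzyloxy)-2-(trimethylsilyl)phenol (not isolated) | Oc1c([Si](C)(C)C)c(OCc2ccccc2)cc(OCc2ccccc2)c1 | intermediate
8 | 3,5-bis(benzyloxy)-2-(trimethylsilyl)phenyl trifluoromethanesulfonate | FC(F)(F)S(=O)(=O)Oc1c([Si](C)(C)C)c(OCc2ccccc2)cc(OCc2ccccc2)c1 | intermediate
9 | ethyl 3-[4-(benzyloxy)phenyl]-3-oxopropanoate | CCOC(=O)CC(=O)c1ccc(OCc2ccccc2)cc1 | starting material
10 | 3,5-bis(benzyloxy)benzyne (not isolated) | C1(OCc2ccccc2)=CC(OCc2ccccc2)=CC#C1 | intermediate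
11 | ethyl 2-{3,5-bis(benzyloxy)-2-[4-(benzyloxy)benzoyl]phenyl}acetate | CCOC(=O)Cc1cc(OCc2ccccc2)cc(OCc2ccccc2)c1C(=O)c1ccc(OCc2ccccc2)cc1 | intermediate
12 | 3,5-bis(benzyloxy)benzaldehyde | O=Cc1cc(OCc2ccccc2)cc(OCc2ccccc2)c1 | starting material
13 | lithium enolate of 11 (not isolated) | CCOC(O[Li])=Cc1cc(OCc2ccccc2)cc(OCc2ccccc2)c1C(=O)c1ccc(OCc2ccccc2)cc1 | intermediate
14 | lithium aldolate, ethyl 2-{3,5-bis(benzyloxy)-2-[4-(benzyloxy)benzoyl]phenyl}-3-[3,5-bis(benzyloxy)phenyl]-3-(lithiooxy)propanoate, diastereomer mixture (not isolated) | CCOC(=O)C(c1cc(OCc2ccccc2)cc(OCc2ccccc2)c1C(=O)c1ccc(OCc2ccccc2)cc1)C(O[Li])c1cc(OCc2ccccc2)cc(OCc2ccccc2)c1 | intermediate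
15 | ethyl 3-acetoxy-2-{3,5-bis(benzyloxy)-2-[4-(benzyloxy)benzoyl]phenyl}-3-[3,5-bis(benzyloxy)phenyl]propanoate, diastereomer mixture (not isolated) | CCOC(=O)C(c1cc(OCc2ccccc2)cc(OCc2ccccc2)c1C(=O)c1ccc(OCc2ccccc2)cc1)C(OC(C)=O)c1cc(OCc2ccccc2)cc(OCc2ccccc2)c1 | intermediate
16 | ethyl (2E)-2-{3,5-bis(benzyloxy)-2-[4-(benzyloxy)benzoyl]phenyl}-3-[3,5-bis(benzyloxy)phenyl]prop-2-enoate | CCOC(=O)/C(c1cc(OCc2ccccc2)cc(OCc2ccccc2)c1C(=O)c1ccc(OCc2ccccc2)cc1)=C/c1cc(OCc2ccccc2)cc(OCc2ccccc2)c1 | intermediate
17 | (2E)-2-{3,5-bis(benzyloxy)-2-[[4-(benzyloxy)phenyl](hydroxy)methyl]phenyl}-3-[3,5-bis(benzyloxy)phenyl]prop-2-en-1-ol, racemic at the carbinol | OC/C(c1cc(OCc2ccccc2)cc(OCc2ccccc2)c1C(O)c1ccc(OCc2ccccc2)cc1)=C/c1cc(OCc2ccccc2)cc(OCc2ccccc2)c1 | intermediate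
18 | (2E)-2-{3,5-bis(benzyloxy)-2-[4-(benzyloxy)benzoyl]phenyl}-3-[3,5-bis(benzyloxy)phenyl]prop-2-enal | O=C/C(c1cc(OCc2ccccc2)cc(OCc2ccccc2)c1C(=O)c1ccc(OCc2ccccc2)cc1)=C/c1cc(OCc2ccccc2)cc(OCc2ccccc2)c1 | intermediate
19 | (1R,2R,3R)-4,6-bis(benzyloxy)-3-[4-(benzyloxy)phenyl]-2-[3,5-bis(benzyloxy)phenyl]-3-hydroxy-2,3-dihydro-1H-indene-1-carboxylic acid 1,3-lactone | O=C(O3)[C@H]1c2cc(OCc4ccccc4)cc(OCc4ccccc4)c2[C@]3(c2ccc(OCc4ccccc4)cc2)[C@H]1c1cc(OCc4ccccc4)cc(OCc4ccccc4)c1 | intermediate
20 | 1-(benzyloxy)-4-bromobenzene | Brc1ccc(OCc2ccccc2)cc1 | starting material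
21 | [4-(benzyloxy)phenyl]lithium (not isolated) | [Li]c1ccc(OCc2ccccc2)cc1 | intermediate
22 | lithium alkoxide of the bridged hemiketal from 21 and the lactone carbonyl of 19, C8 configuration undefined (not isolated) | [Li]OC(O3)(c5ccc(OCc4ccccc4)cc5)[C@H]1c2cc(OCc4ccccc4)cc(OCc4ccccc4)c2[C@]3(c2ccc(OCc4ccccc4)cc2)[C@H]1c1cc(OCc4ccccc4)cc(OCc4ccccc4)c1 | intermediate
23 | [(1R,2R,3R)-4,6-bis(benzyloxy)-3-[4-(benzyloxy)phenyl]-2-[3,5-bis(benzyloxy)phenyl]-3-hydroxy-2,3-dihydro-1H-inden-1-yl][4-(benzyloxy)phenyl]methanone | O=C(c5ccc(OCc4ccccc4)cc5)[C@H]1c2cc(OCc4ccccc4)cc(OCc4ccccc4)c2[C@](O)(c2ccc(OCc4ccccc4)cc2)[C@H]1c1cc(OCc4ccccc4)cc(OCc4ccccc4)c1 | intermediate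
24 | [(1R,2R,3R)-4,6-bis(benzyloxy)-3-[4-(benzyloxy)phenyl]-2-[3,5-bis(benzyloxy)phenyl]-2,3-dihydro-1H-inden-1-yl][4-(benzyloxy)phenyl]methanone | O=C(c5ccc(OCc4ccccc4)cc5)[C@H]1c2cc(OCc4ccccc4)cc(OCc4ccccc4)c2[C@@H](c2ccc(OCc4ccccc4)cc2)[C@H]1c1cc(OCc4ccccc4)cc(OCc4ccccc4)c1 | intermediate
25 | [(1R,2R,3R)-2-(3,5-dihydroxyphenyl)-4,6-dihydroxy-3-(4-hydroxyphenyl)-2,3-dihydro-1H-inden-1-yl](4-hydroxyphenyl)methanone | O=C(c1ccc(O)cc1)[C@H]1c2cc(O)cc(O)c2[C@@H](c2ccc(O)cc2)[C@H]1c1cc(O)cc(O)c1 | target

## Step count and least certain steps

Total step count: 11. Longest linear sequence: 11 steps (1 to 25); compounds 9, 12 and 20 enter as purchased building blocks.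

**Step 8 (key step, proposed new method).**
- Most likely failure: the carbene does not engage the hindered alpha,beta-diaryl enal, or the homoenolate is protonated or diverted to acyl-anion chemistry before it reaches the twisted, electron-rich diaryl ketone, so the C2–C3 bond does not form. Insufficient facial control at C2 is the second concern.
- Fallback with known reactions, setting out from 18 and returning at 19: Luche reduction (NaBH4, CeCl3·7H2O, MeOH–THF, −78 °C) should reduce only the aldehyde and give {2,4-bis(benzyloxy)-6-[(1E)-1-[3,5-bis(benzyloxy)phenyl]-3-hydroxyprop-1-en-2-yl]phenyl}[4-(benzyloxy)phenyl]methanone F1. An Appel reaction (CBr4, PPh3, CH2Cl2, 0 °C) converts it into the allylic bromide F2. Indium powder in THF–water then effects an intramolecular Barbier-type allylation of the ketone through the aryl-bearing allyl terminus, the only ring-forming mode. This is the established closure of allylmetals tethered at the central carbon, and it should give the racemic 3-methylidene indanol F3 with the C2 aryl group cis to the C3 hydroxyl. Hydroboration–oxidation (9-borabicyclo[3.3.1]nonane, THF; NaOH, H2O2) anti to the C2 aryl group gives the racemic all-cis diol F4. Oxidative lactonisation (TEMPO, PhI(OAc)2, CH2Cl2) through the aldehyde and bridged lactol gives racemic lactone. Preparative chromatography on a chiral stationary phase separates 19 from its enantiomer F5. Catalytic enantiocontrol is lost in this detour and replaced by resolution.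

**Step 10.**
- Most likely failure: capture of the C3 cation by the neighbouring cis C8 carbonyl oxygen followed by hydride delivery at C8 (loss of the ketone), or acid-promoted enolisation at C1.
- Fallback, setting out from 19 and returning at 24, which keeps the ketone out of the ionic step and also bypasses step 9: ionic hydrogenolysis of the lactone C3–O bond (Et3SiH, BF3·OEt2, CH2Cl2, −40 °C) with hydride entering anti to the C2 aryl group and the carboxyl group should give (1R,2R,3R)-4,6-bis(benzyloxy)-3-[4-(benzyloxy)phenyl]-2-[3,5-bis(benzyloxy)phenyl]-2,3-dihydro-1H-indene-1-carboxylic acid F6. Neutral redox condensation (PhSSPh, PBu3, MeCN) gives the S-phenyl thioester F7. Base-free Liebeskind–Srogl coupling with 4-(benzyloxy)phenylboronic acid (Pd2(dba)3 as the zerovalent palladium source, tri(2-furyl)phosphine, copper thiophene-2-carboxylate as the monovalent copper mediator, THF, 50 °C) gives ketone 24 without touching C1.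

**Step 11.**
- Most likely failure: reduction at the C8 aryl ketone before the last, hindered benzyl ether at C4 has been cleaved.
- Fallback, from 24 to 25 with no new compound: non-reductive debenzylation with BCl3 and pentamethylbenzene as cation scavenger in CH2Cl2 at −78 °C. This is a Lewis-acid dealkylation cold enough to leave C1 and the cis aroyl/aryl pair alone.

**Step 5.**
- Most likely failure: incomplete elimination or formation of both alkene isomers, with the aldolate oxygen adding reversibly to the neighbouring ketone.
- Fallback, setting out from 11 and returning at 16, which builds the alkene by palladium arylation: alpha-methylenation (paraformaldehyde, K2CO3, Bu4NI, toluene, 60 °C) gives ethyl 2-{3,5-bis(benzyloxy)-2-[4-(benzyloxy)benzoyl]phenyl}prop-2-enoate F8. A Mizoroki–Heck reaction with 1-bromo-3,5-bis(benzyloxy)benzene (Pd(OAc)2, P(o-tolyl)3, Et3N, DMF, 100 °C) places the aryl group on the methylene carbon trans to the ester, giving 16.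

## Further compounds

F1 | step 8 | {2,4-bis(benzyloxy)-6-[(1E)-1-[3,5-bis(benzyloxy)phenyl]-3-hydroxyprop-1-en-2-yl]phenyl}[4-(benzyloxy)phenyl]methanone | OC/C(c1cc(OCc2ccccc2)cc(OCc2ccccc2)c1C(=O)c1ccc(OCc2ccccc2)cc1)=C/c1cc(OCc2ccccc2)cc(OCc2ccccc2)c1
F2 | step 8 | {2,4-bis(benzyloxy)-6-[(1E)-1-[3,5-bis(benzyloxy)phenyl]-3-bromoprop-1-en-2-yl]phenyl}[4-(benzyloxy)phenyl]methanone | BrC/C(c1cc(OCc2ccccc2)cc(OCc2ccccc2)c1C(=O)c1ccc(OCc2ccccc2)cc1)=C/c1cc(OCc2ccccc2)cc(OCc2ccccc2)c1
F3 | step 8 | racemic 5,7-bis(benzyloxy)-1-[4-(benzyloxy)phenyl]-2-[3,5-bis(benzyloxy)phenyl]-3-methylidene-2,3-dihydro-1H-inden-1-ol, hydroxyl cis to the neighbouring aryl group (one enantiomer drawn) | C=C1c2cc(OCc4ccccc4)cc(OCc4ccccc4)c2[C@](O)(c2ccc(OCc4ccccc4)cc2)[C@H]1c1cc(OCc4ccccc4)cc(OCc4ccccc4)c1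
F4 | step 8 | racemic 5,7-bis(benzyloxy)-1-[4-(benzyloxy)phenyl]-2-[3,5-bis(benzyloxy)phenyl]-3-(hydroxymethyl)-2,3-dihydro-1H-inden-1-ol, hydroxyl, aryl and hydroxymethyl groups all cis (one enantiomer drawn) | OC[C@H]1c2cc(OCc4ccccc4)cc(OCc4ccccc4)c2[C@](O)(c2ccc(OCc4ccccc4)cc2)[C@H]1c1cc(OCc4ccccc4)cc(OCc4ccccc4)c1
F5 | step 8 | (1S,2S,3S) enantiomer of lactone 19 | O=C(O3)[C@@H]1c2cc(OCc4ccccc4)cc(OCc4ccccc4)c2[C@@]3(c2ccc(OCc4ccccc4)cc2)[C@@H]1c1cc(OCc4ccccc4)cc(OCc4ccccc4)c1
F6 | step 10 | (1R,2R,3R)-4,6-bis(benzyloxy)-3-[4-(benzyloxy)phenyl]-2-[3,5-bis(benzyloxy)phenyl]-2,3-dihydro-1H-indene-1-carboxylic acid | OC(=O)[C@H]1c2cc(OCc4ccccc4)cc(OCc4ccccc4)c2[C@@H](c2ccc(OCc4ccccc4)cc2)[C@H]1c1cc(OCc4ccccc4)cc(OCc4ccccc4)c1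
F7 | step 10 | S-phenyl (1R,2R,3R)-4,6-bis(benzyloxy)-3-[4-(benzyloxy)phenyl]-2-[3,5-bis(benzyloxy)phenyl]-2,3-dihydro-1H-indene-1-carbothioate | O=C(Sc5ccccc5)[C@H]1c2cc(OCc4ccccc4)cc(OCc4ccccc4)c2[C@@H](c2ccc(OCc4ccccc4)cc2)[C@H]1c1cc(OCc4ccccc4)cc(OCc4ccccc4)c1
F8 | step 5 | ethyl 2-{3,5-bis(benzyloxy)-2-[4-(benzyloxy)benzoyl]phenyl}prop-2-enoate | CCOC(=O)C(=C)c1cc(OCc2ccccc2)cc(OCc2ccccc2)c1C(=O)c1ccc(OCc2ccccc2)cc1
F0 | step 11 | none | none
A1 | alternative 1 | 2-{2-[4-(benzyloxy)benzoyl]-3,5-dimethoxyphenyl}-1-[4-(benzyloxy)phenyl]ethanone | O=C(Cc1cc(OC)cc(OC)c1C(=O)c1ccc(OCc2ccccc2)cc1)c1ccc(OCc2ccccc2)cc1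
A2 | alternative 2 | 3-{[tert-butyl(dimethyl)silyl]oxy(4-methoxyphenyl)methyl}-2-(3,5-dimethoxyphenyl)-5,7-dimethoxy-1-(4-methoxyphenyl)-1H-inden-1-ol, carbinol configured as drawn, silyl ether centre undefined | COc1ccc(cc1)C(O[Si](C)(C)C(C)(C)C)C1=C(c2cc(OC)cc(OC)c2)[C@](O)(c2ccc(OC)cc2)c2c(OC)cc(OC)cc12
A3 | alternative 3 | (1R,2R,3R)-2-(3,5-dimethoxyphenyl)-N,4,6-trimethoxy-3-(4-methoxyphenyl)-N-methyl-2,3-dihydro-1H-indene-1-carboxamide | CON(C)C(=O)[C@H]1c2cc(OC)cc(OC)c2[C@@H](c2ccc(OC)cc2)[C@H]1c1cc(OC)cc(OC)c1
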